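**Retrosynthetic overview**

1. The target is a phenanthrene (ring A: C5–C8 with 7-OMe; ring B: C9/C10; ring C: C1–C4 with 2-Cl and 3-OH) whose C4 carries phenol ring D and whose C6 carries chlorophenol ring E. A CH2CH2 bridge from ring E to ring D closes a 12-membered ring through C4–C4a–C4b–C5–C6.
2. Key disconnection, both bonds in one operation: C10–C10a (closes ring B) and the bond between the bridge CH2 remote from ring E and the ring D carbon para to the ring D oxygen (closes the macrocycle). Both are made by twofold B-alkyl Suzuki–Miyaura coupling of an open quateraryl D–C–A–E that carries two aryl iodides and two vinyl groups.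
3. Enabling feature: C10a of ring C and the bridge-bearing carbon of ring D are the positions para to the two oxygens of the C4–ring D biphenol. C9 (on C8a of ring A) and the benzylic bridge carbon (on ring E) are both former formyl carbons ortho to a biaryl bond. One double iodination and one double Wittig therefore arm the cascade, and because the macrocycle runs through the bay carbons C4a–C4b, closing ring B holds rings D and E within reach.
4. The quateraryl comes from three Suzuki–Miyaura couplings (ring C–ring D after directed ortho-metalation; ring E–ring A; then C4a–C4b). Chlorines and oxygens come in with the four benzene building blocks.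
5. Ring order: rings A, C, D, E are bought as benzenes; ring B (6-membered, dihydro level) and then the 12-membered ring form in step 11; ring B is aromatised in step 13 by phenol-directed DDQ dehydrogenation; debenzylation ends the route.

Key step: step 11

Remark: the target has no stereocentre and its SMILES defines no axial configuration, so all compounds are drawn without stereodescriptors (hindered biaryl intermediates are carried as rotamer mixtures); 1, 5, 7 and 10 are taken as commercial; phenanthrene locants C1–C10a are used for rings A–C from compound 14 onwards.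

**Route**

Step 1
Reactants: 1 5-bromo-2-chlorophenol
Product: 2 4-bromo-1-chloro-2-(methoxymethoxy)benzene
Conditions: NaH, MOMCl, DMF, 0 °C → rt
Reagents that add atoms: chloromethyl methyl ether, COCCl
Why: Williamson-type O-alkylation of the sodium phenoxide installs the MOM ether, which directs the ortho-metalation of step 2 and can later be removed without touching benzyl ethers.

Step 2
Reactants: 2 4-bromo-1-chloro-2-(methoxymethoxy)benzene
Product: 4 1-bromo-4-chloro-2-iodo-3-(methoxymethoxy)benzene, via aryllithium 3 (not isolated)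
Conditions: LiN(iPr)2 (1.1 equiv), THF, −78 °C; then I2, −78 °C → rt
Reagents that add atoms: iodine, [I][I]
Why: Directed ortho-metalation: the hydrogen between OMOM and Br is the most acidic ring hydrogen (oxygen coordination plus two flanking inductive groups), the amide base does not exchange the halogens, and the aryllithium is trapped by iodine at −78 °C before LiBr can be lost.

Step 3
Reactants: 4 1-bromo-4-chloro-2-iodo-3-(methoxymethoxy)benzene; 5 [2-(benzyloxy)phenyl]boronic acid
Product: 6 2'-(benzyloxy)-6-bromo-3-chloro-2-(methoxymethoxy)-1,1'-biphenyl (rings C–D)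
Conditions: Pd(PPh3)4 (5 mol%), Na2CO3, DME/H2O, 80 °C
Reagents that add atoms: none
Why: Suzuki–Miyaura coupling selective for the C–I bond, because oxidative addition of zerovalent palladium to C–I is much faster than to C–Br or C–Cl and the remaining bromide ends up shielded by the new ortho aryl group.

Step 4
Reactants: 7 2-bromo-3-hydroxybenzaldehyde
Product: 8 2-bromo-6-chloro-3-hydroxybenzaldehyde
Conditions: NCS, p-TsOH·H2O (10 mol%), MeCN, rt
Reagents that add atoms: N-chlorosuccinimide, O=C1CCC(=O)N1Cl
Why: Electrophilic aromatic chlorination para to the hydroxyl, the usual site of halogenation of 3-hydroxybenzaldehydes, with the position between OH and CHO blocked by bromine.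

Step 5
Reactants: 8 2-bromo-6-chloro-3-hydroxybenzaldehyde
Product: 9 3-(benzyloxy)-2-bromo-6-chlorobenzaldehyde
Conditions: BnBr, K2CO3, DMF, rt
Reagents that add atoms: benzyl bromide, BrCc1ccccc1
Why: Williamson benzylation of the phenoxide; the benzyl ether is chosen because it should survive acid, boranes, palladium catalysis and DDQ until the last step.

Step 6
Reactants: 9 3-(benzyloxy)-2-bromo-6-chlorobenzaldehyde; 10 (4-formyl-2-methoxyphenyl)boronic acid
Product: 11 6-(benzyloxy)-3-chloro-2'-methoxy-[1,1'-biphenyl]-2,4'-dicarbaldehyde (rings E–A)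
Conditions: Pd(dppf)Cl2·CH2Cl2 (5 mol%), K3PO4, dioxane/H2O, 90 °C
Reagents that add atoms: none
Why: Suzuki–Miyaura coupling at the C–Br bond, which is activated by the ortho formyl group, while Pd(dppf)Cl2 should leave the aryl chloride untouched.

Step 7
Reactants: 11 6-(benzyloxy)-3-chloro-2'-methoxy-[1,1'-biphenyl]-2,4'-dicarbaldehyde
Product: 12 6-(benzyloxy)-5'-bromo-3-chloro-2'-methoxy-[1,1'-biphenyl]-2,4'-dicarbaldehyde
Conditions: NBS, DMF, rt → 45 °C
Reagents that add atoms: N-bromosuccinimide, O=C1CCC(=O)N1Br
Why: Electrophilic aromatic bromination para to the methoxy group of ring A and ortho to its formyl group (the pattern of 3-methoxybenzaldehydes); ring E should be slower because its open positions are only ortho or meta to its ether oxygen on a ring that also carries chlorine and formyl.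

Step 8
Reactants: 6 2'-(benzyloxy)-6-bromo-3-chloro-2-(methoxymethoxy)-1,1'-biphenyl; 12 6-(benzyloxy)-5'-bromo-3-chloro-2'-methoxy-[1,1'-biphenyl]-2,4'-dicarbaldehyde
Product: 14 6-(benzyloxy)-5'-[2'-(benzyloxy)-5-chloro-6-(methoxymethoxy)-[1,1'-biphenyl]-2-yl]-3-chloro-2'-methoxy-[1,1'-biphenyl]-2,4'-dicarbaldehyde (quateraryl dialdehyde D–C–A–E), via pinacol boronate 13 (not isolated)
Conditions: B2pin2, Pd(dppf)Cl2·CH2Cl2 (5 mol%), KOAc, dioxane, 90 °C; then 12, K3PO4, H2O, 90 °C
Reagents that add atoms: none
Why: Miyaura borylation of bromide 6, followed in the same flask by Suzuki–Miyaura coupling with the formyl-activated bromide 12, builds the future C4a–C4b bond; both aryl chlorides should be inert to Pd(dppf)Cl2.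

Step 9
Reactants: 14 quateraryl dialdehyde D–C–A–E
Product: 15 6-(benzyloxy)-5'-[2'-(benzyloxy)-5-chloro-3,5'-diiodo-6-(methoxymethoxy)-[1,1'-biphenyl]-2-yl]-3-chloro-2'-methoxy-[1,1'-biphenyl]-2,4'-dicarbaldehyde (diiodo dialdehyde; iodine on future C10a of ring C and on ring D para to OBn)
Conditions: NIS (2.3 equiv), (CF3)2CHOH, 0 °C → rt
Reagents that add atoms: N-iodosuccinimide, O=C1CCC(=O)N1I
Why: Electrophilic aromatic iodination: rings A and E are deactivated by their formyl groups, so iodine should enter only para to the ether oxygens of rings C and D, which on ring C is the single open ortho/para position.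

Step 10
Reactants: 15 diiodo dialdehyde
Product: 16 6-(benzyloxy)-5'-[2'-(benzyloxy)-5-chloro-3,5'-diiodo-6-(methoxymethoxy)-[1,1'-biphenyl]-2-yl]-3-chloro-2'-methoxy-2,4'-divinyl-1,1'-biphenyl (diiodo bis-styrene)
Conditions: Ph3PCH3Br, KOtBu, THF, 0 °C → rt
Reagents that add atoms: methyltriphenylphosphonium bromide, C[P+](c1ccccc1)(c1ccccc1)c1ccccc1.[Br-]
Why: Twofold Wittig methylenation of the two non-enolisable aryl aldehydes; aryl iodides, MOM and benzyl ethers are inert to the ylide.

Step 11
Reactants: 16 diiodo bis-styrene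
Product: 19 MOM-protected macrocyclic 9,10-dihydrophenanthrene (the 9,10-dihydro target with 3-OMOM and O-benzyl on rings D and E), via bis-alkylborane 17 (not isolated), via dihydrophenanthrene alkylborane 18 (not isolated)
Conditions: 9-BBN (3 equiv), THF, rt; then syringe-pump addition to Pd(dppf)Cl2·CH2Cl2 (20 mol%), AsPh3 (20 mol%), Cs2CO3, DMF/THF/H2O, 60 °C, final 1 mM
Reagents that add atoms: none
Why: 9-BBN adds to both vinyl groups at the terminal carbon to give bis(B-alkyl-9-BBN) 17; zerovalent palladium inserts into the two C–I bonds, and base-assisted transmetalation and reductive elimination form two C(sp3)–C(sp2) bonds, the closest known reaction type being the intramolecular B-alkyl Suzuki–Miyaura coupling used for carbocycle and macrocycle closure. Ring B closes in a 6-membered mode (C10 to C10a through a 7-membered palladacycle) because the borylethyl arm on C8a and the iodide on C10a sit ortho,ortho' on the same biaryl, which turns the flexible quateraryl into the 4,6-diaryl-9,10-dihydrophenanthrene 18 with rings D and E held across the bay. The 12-membered ring then closes in a macrocyclisation mode by joining the bridge CH2 remote from ring E to the ring D carbon para to the benzyloxy group; the product ring is the same whichever closure comes first, since it runs through C4a–C4b and not through C9/C10. No stereocentre is formed. The step needs pairing selectivity and chemoselectivity for C–I over C–Cl: the two mismatched borane/iodide pairings would give 9-membered rings spanning a meta-linked arene, Pd(dppf)Cl2 should not insert into the aryl chlorides at 60 °C, and high dilution holds back oligomers.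

Step 12
Reactants: 19 MOM-protected macrocyclic 9,10-dihydrophenanthrene
Product: 20 macrocyclic 9,10-dihydrophenanthren-3-ol (the 9,10-dihydro target with free C3–OH and O-benzyl on rings D and E)
Conditions: HCl (conc., cat.), MeOH/THF, 45 °C
Reagents that add atoms: none
Why: Acid-catalysed acetal exchange with methanol removes only the MOM ether; benzyl ethers, the methyl ether and the aryl chlorides are stable to HCl in methanol.

Step 13
Reactants: 20 macrocyclic 9,10-dihydrophenanthren-3-ol
Product: 22 ring D/ring E bis(benzyl ether) of the target (free C3–OH), via para-quinone methide 21 (not isolated)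
Conditions: DDQ (1.05 equiv), 1,4-dioxane, 0 °C → rt
Reagents that add atoms: none
Why: Quinone dehydrogenation: the free C3 phenol makes the para benzylic C10–H the most hydridic site, DDQ should convert it into para-quinone methide 21, and loss of a C9 proton then gives the aromatic phenanthrene, whereas the bridge CH2 para to a benzyl ether should react far more slowly.

Step 14
Reactants: 22 ring D/ring E bis(benzyl ether) of the target
Product: 23 target, 2-chloro-7-methoxyphenanthren-3-ol bridged from C4 (ring D, 2-hydroxyphenyl-1,5-diyl) through CH2CH2 to ring E (3-chloro-6-hydroxy-1,2-phenylene) on C6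
Conditions: BCl3, C6HMe5, CH2Cl2, −78 °C → −40 °C
Reagents that add atoms: none
Why: Lewis acid debenzylation in which BCl3 ionises the aryl benzyl ethers and pentamethylbenzene traps the benzyl cation by Friedel–Crafts alkylation, conditions under which the aryl methyl ether and the aryl chlorides should stay intact.

**Compound list**

1 | 5-bromo-2-chlorophenol | Oc1cc(Br)ccc1Cl | starting material
2 | 4-bromo-1-chloro-2-(methoxymethoxy)benzene | COCOc1cc(Br)ccc1Cl | intermediate
3 | [6-bromo-3-chloro-2-(methoxymethoxy)phenyl]lithium | COCOc1c([Li])c(Br)ccc1Cl | intermediate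
4 | 1-bromo-4-chloro-2-iodo-3-(methoxymethoxy)benzene | COCOc1c(I)c(Br)ccc1Cl | intermediate
5 | [2-(benzyloxy)phenyl]boronic acid | OB(O)c1ccccc1OCc1ccccc1 | starting material
6 | 2'-(benzyloxy)-6-bromo-3-chloro-2-(methoxymethoxy)-1,1'-biphenyl | COCOc1c(Cl)ccc(Br)c1-c1ccccc1OCc1ccccc1 | intermediate
7 | 2-bromo-3-hydroxybenzaldehyde | O=Cc1cccc(O)c1Br | starting material
8 | 2-bromo-6-chloro-3-hydroxybenzaldehyde | O=Cc1c(Cl)ccc(O)c1Br | intermediate
9 | 3-(benzyloxy)-2-bromo-6-chlorobenzaldehyde | O=Cc1c(Cl)ccc(OCc2ccccc2)c1Br | intermediate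
10 | (4-formyl-2-methoxyphenyl)boronic acid | COc1cc(C=O)ccc1B(O)O | starting material
11 | 6-(benzyloxy)-3-chloro-2'-methoxy-[1,1'-biphenyl]-2,4'-dicarbaldehyde | COc1cc(C=O)ccc1-c1c(OCc2ccccc2)ccc(Cl)c1C=O | intermediate
12 | 6-(benzyloxy)-5'-bromo-3-chloro-2'-methoxy-[1,1'-biphenyl]-2,4'-dicarbaldehyde | COc1cc(C=O)c(Br)cc1-c1c(OCc2ccccc2)ccc(Cl)c1C=O | intermediate
13 | 2-[2'-(benzyloxy)-5-chloro-6-(methoxymethoxy)-[1,1'-biphenyl]-2-yl]-4,4,5,5-tetramethyl-1,3,2-dioxaborolane | COCOc1c(Cl)ccc(B2OC(C)(C)C(C)(C)O2)c1-c1ccccc1OCc1ccccc1 | intermediate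
14 | quateraryl dialdehyde D–C–A–E: 6-(benzyloxy)-5'-[2'-(benzyloxy)-5-chloro-6-(methoxymethoxy)-[1,1'-biphenyl]-2-yl]-3-chloro-2'-methoxy-[1,1'-biphenyl]-2,4'-dicarbaldehyde | COCOc1c(Cl)ccc(-c2cc(-c3c(OCc4ccccc4)ccc(Cl)c3C=O)c(OC)cc2C=O)c1-c1ccccc1OCc1ccccc1 | intermediate
15 | diiodo dialdehyde: 14 with iodine on ring C para to OMOM and on ring D para to OBn | COCOc1c(Cl)cc(I)c(-c2cc(-c3c(OCc4ccccc4)ccc(Cl)c3C=O)c(OC)cc2C=O)c1-c1cc(I)ccc1OCc1ccccc1 | intermediate
16 | diiodo bis-styrene: 15 with both CHO groups converted into vinyl | COCOc1c(Cl)cc(I)c(-c2cc(-c3c(OCc4ccccc4)ccc(Cl)c3C=C)c(OC)cc2C=C)c1-c1cc(I)ccc1OCc1ccccc1 | intermediate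
17 | bis-alkylborane: 16 with each vinyl converted into CH2CH2-(9-borabicyclo[3.3.1]nonan-9-yl) | COCOc1c(Cl)cc(I)c(-c2cc(-c3c(OCc4ccccc4)ccc(Cl)c3CCB3C4CCCC3CCC4)c(OC)cc2CCB2C3CCCC2CCC3)c1-c1cc(I)ccc1OCc1ccccc1 | intermediate
18 | dihydrophenanthrene alkylborane: 2-chloro-7-methoxy-3-(methoxymethoxy)-9,10-dihydrophenanthrene with 2-(benzyloxy)-5-iodophenyl on C4 and, on C6, the ring E aryl (6-benzyloxy-3-chloro) carrying the CH2CH2-9-BBN arm | COc1cc2CCc3cc(Cl)c(OCOC)c(-c4cc(I)ccc4OCc4ccccc4)c3-c2cc1-c1c(OCc2ccccc2)ccc(Cl)c1CCB1C2CCCC1CCC2 | intermediate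
19 | MOM-protected macrocyclic 9,10-dihydrophenanthrene (9,10-dihydro target, 3-OMOM, O-benzyl on rings D and E) | COc1cc2CCc3cc(Cl)c(OCOC)c4c3-c2cc1-c1c(OCc2ccccc2)ccc(Cl)c1CCc1ccc(OCc2ccccc2)c-4c1 | intermediate
20 | macrocyclic 9,10-dihydrophenanthren-3-ol (9,10-dihydro target, free C3–OH, O-benzyl on rings D and E) | COc1cc2CCc3cc(Cl)c(O)c4c3-c2cc1-c1c(OCc2ccccc2)ccc(Cl)c1CCc1ccc(OCc2ccccc2)c-4c1 | intermediate
21 | para-quinone methide of 20 (C3=O, C10=C10a) | COc1cc2CC=C3C=C(Cl)C(=O)C4=C3c2cc1-c1c(OCc2ccccc2)ccc(Cl)c1CCc1ccc(OCc2ccccc2)c4c1 | intermediate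
22 | ring D/ring E bis(benzyl ether) of the target | COc1cc2ccc3cc(Cl)c(O)c4c3c2cc1-c1c(OCc2ccccc2)ccc(Cl)c1CCc1ccc(OCc2ccccc2)c-4c1 | intermediate
23 | target CNP0310669.0 | COc1cc2ccc3cc(Cl)c(O)c4c3c2cc1-c1c(O)ccc(Cl)c1CCc1ccc(O)c-4c1 | target

**Step count and risks**

Total steps: 14. Longest linear sequence: 11 steps (7 → 23, steps 4–14).

Steps most likely to fail:

1. Step 11. The 12-membered closure may lose to intermolecular coupling (oligomers), to protodeboronation of the ring E alkylborane or reduction of the ring D iodide, or to slow rotation about the C4–ring D bond that keeps the iodide edge of ring D turned away from ring E. The fallback sets out from 16 and comes back at 19, replacing the base-activated borane by a preformed alkylzinc so that the couplings run without base or water and can be heated. Hydroboration–oxidation of 16 (9-BBN, THF; then NaBO3·4H2O) should give the bis(2-hydroxyethyl) quateraryl F1. Iodination of both primary alcohols (I2, PPh3, imidazole, CH2Cl2) should give the bis(2-iodoethyl) quateraryl F2. Zinc insertion into the two alkyl C–I bonds (Zn dust activated with TMSCl, DMA, 25–40 °C, under which the electron-rich aryl iodides are expected to stay intact) should give the bis(alkylzinc iodide) F3. Slow addition of F3 to Pd(dppf)Cl2·CH2Cl2 in THF/DMA at 50–70 °C should close ring B and the macrocycle by double intramolecular Negishi coupling to 19.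

2. Step 9. Iodination at the ring C position next to ring A may stall for steric reasons, and the acidic medium may cleave the MOM acetal part-way. The fallback sets out from 14 and comes back at 15, using the free phenol as the directing group. Removal of the MOM group from 14 (HCl, MeOH/THF) should give the quateraryl phenol dialdehyde F4. NIS (2.2 equiv) with catalytic TFA in MeCN should then iodinate ring C at the only open position para to the free hydroxyl and ring D para to its benzyloxy group, with no acetal left to lose, giving the diiodo phenol dialdehyde F5. Re-protection (NaH, MOMCl, DMF) returns 15.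

3. Step 2. The aryllithium flanked by bromine may lose LiBr (aryne formation) or undergo halogen migration before the iodine quench. The fallback avoids lithiation next to bromine; it sets out from 5 and comes back at boronate 13. Suzuki–Miyaura coupling of 5 with commercial 2-iodoresorcinol F6 (Pd(dppf)Cl2·CH2Cl2, K3PO4, dioxane/H2O) should give 2'-(benzyloxy)-[1,1'-biphenyl]-2,6-diol F7. Monochlorination with NCS (1.0 equiv, MeCN, 0 °C) at one of the two symmetry-equivalent positions ortho/para to the hydroxyls should give 2'-(benzyloxy)-3-chloro-[1,1'-biphenyl]-2,6-diol F8. Alkylation with one equivalent each of K2CO3 and MOMCl is expected to favour the more acidic hydroxyl next to chlorine and give 2'-(benzyloxy)-5-chloro-6-(methoxymethoxy)-[1,1'-biphenyl]-2-ol F9. Triflation (Tf2O, pyridine) should give the aryl triflate F10, which takes the place of bromide 6 in the borylation half of step 8 and delivers 13.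

**Further compounds**

F1 | step 11 | bis(2-hydroxyethyl) quateraryl (16 with each vinyl converted into CH2CH2OH) | COCOc1c(Cl)cc(I)c(-c2cc(-c3c(OCc4ccccc4)ccc(Cl)c3CCO)c(OC)cc2CCO)c1-c1cc(I)ccc1OCc1ccccc1
F2 | step 11 | bis(2-iodoethyl) quateraryl | COCOc1c(Cl)cc(I)c(-c2cc(-c3c(OCc4ccccc4)ccc(Cl)c3CCI)c(OC)cc2CCI)c1-c1cc(I)ccc1OCc1ccccc1
F3 | step 11 | bis(alkylzinc iodide) | COCOc1c(Cl)cc(I)c(-c2cc(-c3c(OCc4ccccc4)ccc(Cl)c3CC[Zn]I)c(OC)cc2CC[Zn]I)c1-c1cc(I)ccc1OCc1ccccc1
F4 | step 9 | quateraryl phenol dialdehyde (14 without MOM) | Oc1c(Cl)ccc(-c2cc(-c3c(OCc4ccccc4)ccc(Cl)c3C=O)c(OC)cc2C=O)c1-c1ccccc1OCc1ccccc1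
F5 | step 9 | diiodo phenol dialdehyde (15 without MOM) | Oc1c(Cl)cc(I)c(-c2cc(-c3c(OCc4ccccc4)ccc(Cl)c3C=O)c(OC)cc2C=O)c1-c1cc(I)ccc1OCc1ccccc1
F6 | step 2 | 2-iodoresorcinol | Oc1cccc(O)c1I
F7 | step 2 | 2'-(benzyloxy)-[1,1'-biphenyl]-2,6-diol | Oc1cccc(O)c1-c1ccccc1OCc1ccccc1
F8 | step 2 | 2'-(benzyloxy)-3-chloro-[1,1'-biphenyl]-2,6-diol | Oc1ccc(Cl)c(O)c1-c1ccccc1OCc1ccccc1
F9 | step 2 | 2'-(benzyloxy)-5-chloro-6-(methoxymethoxy)-[1,1'-biphenyl]-2-ol | COCOc1c(Cl)ccc(O)c1-c1ccccc1OCc1ccccc1
F10 | step 2 | 2'-(benzyloxy)-5-chloro-6-(methoxymethoxy)-[1,1'-biphenyl]-2-yl trifluoromethanesulfonate | COCOc1c(Cl)ccc(OS(=O)(=O)C(F)(F)F)c1-c1ccccc1OCc1ccccc1
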